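The product, G and J together, is what you wanted a quick number for, with your hunch that the smaller Q here would shift it from the dawn run.

| flask | E | D | Q | remark | time |
|---|---|---|---|---|---|
| spring | 10 mM | 7.5 mM (fed, over 80 s) | 0.50 mM | run made earlier |  |
| summer | 10 mM | 11 mM (fed, over 80 s) | 0.50 mM | run made earlier |  |
| dawn | 10 mM | 15 mM (fed, over 80 s) | 0.75 mM | run made earlier |  |
| flask | 10 mM | 15.0 mM (fed, over 80 s) | 0.500 mM |  | 5.0 h |

- spring (time / h: G / %, J / %, E / %): 1.50: 22.9, 21.8, 0.8; 3.00: 20.8, 19.1, 0.7; 5.00: 20.5, 19.4, 0; 6.00: 19.9, 17.5, 0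
- summer (time / h: G / %, J / %, E / %): 1.50: 37.0, 35.3, 0; 3.00: 38.4, 35.9, 0; 5.00: 36.7, 35.7, 0; 6.00: 38.2, 36.0, 0.3
- dawn (time / h: G / %, J / %, E / %): 0.500: 42.5, 39.7, 0.6; 1.00: 42.7, 40.6, 0; 2.50: 42.1, 40.0, 0.3; 6.00: 43.0, 41.2, 0.6

(scatter of a reading: 0.5 percentage points)

1. how much G there is at 5.0 h, in percent of the E charged
2. how much J there is at 5.0 h, in percent of the E charged

1. I called e the usable D per E charged, counting each Q as costing one D, which is my own assumption. Spring had 0.700, so there D was the limiting reagent, and G plus J read 37.4% at 6.00 h.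

2. At the rich end, dawn averaged 42.6% G and 40.4% J, so by these readings 17.0% of the E charged, the missing share, stood in neither G nor J at e = 1.42.

3. I carried the loss product, the missing share times e 0.243. Summer, at e = 1.05, read 0.280, and I used dawn's value.

4. This flask has e = 1.45, which is 0.0300 above dawn and small against e itself. So on this reckoning your Q shift brings the missing share to 16.8%. Split as at dawn, that gave me 42.7% G and 40.5% J.

The forecast said 44.6% G and 42.4% J, above my numbers, expecting “the cap to be slightly higher”.

The flask gave 43.0% G and 40.8% J at 5.0 h.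

    E ⇌ X, rate k1*(cs1 - [X]) while solid is left; crystals form when [X] > cs1 (solubility = 5.40 mM, k = 0.320 min⁻¹)
    G ⇌ J (K = 0.950, k = 0.510 min⁻¹)
    D + Q → Z (k = 390 L mol⁻¹ min⁻¹)
    X + D → G (k = 21.0 L mol⁻¹ min⁻¹)
    X + G → L (k = 6.10 L mol⁻¹ min⁻¹)

During the feed Q fell to 2.41% of its charge by 0.0222 h, and while X stood, X + D made G, X + G made L, and G and J relaxed with a half-life of 0.662 min. X stood at 0% at 2.50 h, and from then to 5.0 h the largest change in the share of any substrate, intermediate or product was 0 percentage points, with 35% of the charged D left. The flask's loss product came to 0.235, the missing share standing as L at 16.2%, each L counted as two E. With all else held, the J at 5.0 h had moved by 5 points at D of 11.1 mM and of 33.7 mM. In the neighbour flask with 25 mM of D, e was 2.45, so dawn's loss product gave 9.92% missing, and L in that flask held 8.38%.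

The runs come from a simulation with constants of no real substance; noise was put on by code.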